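(The earlier runs and the new flask were generated by integration on assumed constants, and the scatter is random.)

The ratio of [L] charged to [L] now is the reading we would follow in the blue flask, and it gives you your quick number.

- blue: L 0.050 M; Q 0.045 M; the very flask that is asked about, followed so far
- flask: L 0.050 M; Q 0.0450 M; time 2.5 h

- blue (time / min: L / %, Z / %): 2.50: 90, 9; 6.00: 76, 16; 12.0: 62, 26; 30.0: 38, 37

(scatter of a reading: 1.5 percentage points)

- a species is counted by the L in it: one G counts as two
- the analysis behind the earlier runs scatters by 1.5 percentage points, standard deviation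
- on the list of suspects stand: L + Q -> Z; Q + Z -> X; 2 L -> G; Z -> E

- L at 2.5 h, in percent of the L charged
- Z at 2.5 h, in percent of the L charged
- X at 2.5 h, in percent of the L charged

In the blue flask Q is charged at 0.0450 M against 0.050 M of L, so we take L + Q → Z and the pairing of two L to G as both going with [L] squared, and then this ratio climbs in a straight line with time. We call its rise above one per hour the clock (the apparent second-order rate constant times the charge of L): 3.26 h⁻¹ from L 38% at 30.0 min. The reading at 12.0 min gives 3.06 h⁻¹, with a scatter of 1.5 percentage points on each L.

Carried to 2.5 h, the ratio is one plus clock times time, so we commit to L 10.9%. Your forecast gives L 12.5%, Z 38% and X 18%, with the remark: “I lean towards X but keep the range wide”. Our L is lower than yours by 1.6 points. The clock gives no number for Z or X, so we add none. Take Q as well as L and Z in the blue flask: Q + Z → X spends Q after Z is made, and Z → E does not.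

The flask gives L 8.77%, Z 22.1% and X 2.04%.

    L + Q → Z (k = 47.9 L mol⁻¹ h⁻¹)
    Q + Z → X (k = 1.67 L mol⁻¹ h⁻¹)
    2 L → G (k = 7.52 L mol⁻¹ h⁻¹)
    Z → E (k = 0.595 h⁻¹)

In this flask at 2.50 h, E stands at 46.5%, more than X at 2.04%. The clock's L of 10.9% lies 2.1 points above the flask's. For the same flask read at 1.0 h, the clock gives L 23.5%, and that reading holds L 22.7%.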